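Remark on the chemistry: flavone numbering is used for the target (O1, C2, C3, C4, C4a, C5 to C8, C8a; ring B C1' to C6'). The open chain is numbered C1 to C9 from its ester carbon, so chain C1, C3, C5, C6, C7, C8 and C9 become flavone C5, C7, C8a, C4a, C4, C3 and C2.

Assumption: the target has no stereocentre. Compounds 14, 15 and 16 carry one enolisable centre (chain C8) and are racemic; this is of no consequence because C8 ends as the sp2 carbon C3.

## Analysis of the target

The target is a flavone: a benzo ring A fused to a pyranone ring C, with a 2,5-dihydroxy-4-methoxyphenyl ring B on C2, a 3-methylbut-2-enyl (prenyl) group on C3 and hydroxyls on C5 and C7. It has no stereocentre and no stereogenic double bond; a stereocentre exists only while C3 is sp3 in open-chain precursors and vanishes when ring C is formed. The sensitive groups are the trisubstituted prenyl alkene (strong acid, electrophiles and hydrogenation are excluded), the para-dihydroxy pattern of ring B (oxidised to a quinone in air under base once unmasked) and four free phenols beside a single methyl ether at C4', which rules out any late selective demethylation. Three things make the synthesis hard. The prenyl group must sit on C3, between two carbonyl-derived carbons, and not on oxygen. Five aryl oxygens must be told apart. Ring B has its own ortho hydroxyl at C2', so a C2/C4 diketone with free phenols on both sides could close to two different chromones. The strategy rests on ring A: the carbons C4a, C5, C6, C7, C8 and C8a carry oxygen on the alternate atoms C5, C7 and C8a and the acyl carbon C4 on C4a. That is the pattern of a folded poly-β-carbonyl chain whose methylene next to C4 has attacked a carboxyl carbon three acetate units away, so the C4a–C5 bond can be made by a Claisen cyclisation and all three ring A oxygens can come from carbonyl groups without protection. The resulting acylphloroglucinol is symmetric about the acyl group, so either ortho hydroxyl gives the same ring C.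

## Retrosynthetic reasoning

Target 19 from 18. The last operation removes only the two methoxymethyl acetals from O2' and O5'. These acetals survive organolithium, polyanion and alkoxide chemistry, come off in dilute protic acid that a C-prenyl group tolerates, and keep the hydroquinone masked until the end.

Flavone 18 from diketone 16. The O1–C2 bond is cut, the forward reaction being a cyclodehydration through hemiketal 17. In 16 the ring A hydroxyls are free and equivalent, while the ortho oxygen of ring B is still an acetal, so ring C can close in one direction only. This is the reason the acetals must outlast the ring closure.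

Diketone 16 from tetraketo ester 15. The C4a–C5 bond of ring A (chain C6–C1) is cut, opening the carbocycle to an acyclic chain. This is the only ring A bond whose formation leaves C5, C7 and C8a as carbonyl-derived phenols, so one ring and one skeletal bond are gained with no protecting group on ring A. The forward reaction must favour Claisen closure over the aldol modes of the same chain.

Tetraketo ester 15 from pyranone 14. Chain 15 is too prone to uncontrolled cyclisation to be stored, so it is traced to 14, in which C1 and the oxygen on C5 are tied together as a lactone. In 14 only C6 and C8 are enolisable, so it can be purified and kept. The forward reaction is ring opening by the same magnesium alkoxide that then effects the Claisen closure, so 15 exists only in the flask in which it cyclises.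

Pyranone 14 from pyranone 12 and ester 5. The C8–C9 bond is cut. Cutting C6–C7 instead, with an acyl donor that already contains C7, C8 and C9, is not workable: such a donor has a hydrogen on C8 between two carbonyls, and the strongly basic terminal carbanion of a polyanion would remove it instead of attacking the carbonyl. Ester 5 has no α-hydrogen. The prenyl chain is already on the attacking carbon of trianion 13, so no late alkylation among several acidic methylenes is needed.

Pyranone 12 from lactone 10 and amide 9. The C6–C7 bond is cut. Lactone 10 already holds chain C1 to C6 with the correct oxygenation, and its methyl carbon becomes the nucleophile in dianion 11. Amide 9 has only ordinary amide α-hydrogens and gives the ketone without over-addition.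

Amide 9 from amide 6 and bromide 7. The bond between chain C8 and the prenyl methylene is cut. Displacement at the primary allylic carbon by enolate 8 gives the linear prenyl group.

Ester 5 from diol 1. The carboxyl carbon is removed back to aryllithium 4 and bromide 3, the bromine back to bis-acetal 2, and the acetals back to the commercial diol 1. Bromination para to the methoxy group places the future C1' correctly, and halogen–metal exchange fixes the carbanion there.

## Alternatives that were turned down

Alternative 1: Ring B is built de novo instead of ring A. The disconnection removes C2', C3', C4' and C5' and leaves a chromone with an alkyne on C2. In the forward key step the ethynylchromone A2 is heated with the Cr(CO)5 methoxy(1-methoxyvinyl)carbene complex A3 (Dötz benzannulation). Alkyne insertion, carbonyl insertion and electrocyclisation form C5'–C6', C1'–C2' and C2'–C3' and give the para-methoxyphenol A1. In its favour, the larger alkyne substituent ends ortho to the new hydroxyl, so the C2' hydroxyl is born free and differentiated, and ring C already exists, so no closure ambiguity arises. On this point it is stronger than the chosen route. Against it, A1 carries a methyl ether on O5' where the target has a hydroxyl; this must be corrected by oxidative demethylation to the quinone and reduction, two redox steps next to the prenyl alkene. A2 must first be assembled with rings A and C, the prenyl group and a C2 alkyne, which is a longer sequence than the whole chosen route. The alkyne is conjugated to an electron-poor pyranone and is a poor benzannulation partner, the prenyl alkene can intercept the carbene, and chromium is used stoichiometrically. The approach builds the one ring that can be bought. In its place the chosen strategy takes ring B from diol 1 in three steps and makes ring A unprotected.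

Alternative 2: The C4a–C4 and C4–C3 bonds are cut, with C4 supplied as a carbonylating gas. In the forward key step the symmetric ring A iodide A5 and the ring B ketone A6 are coupled carbonylatively by a zerovalent palladium catalyst carrying a wide-bite-angle bisphosphine, with base, giving the 2-prenyl-1,3-diketone A4. In its favour, carbonylative α-arylation of ketones is an established catalytic reaction, the route is convergent, and A6 would come in one step from aryllithium 4 and amide 9. In convergence and in the predictability of the bond-forming step it is at least as strong as the chosen route, and the step count is similar. Against it, A5 is a very electron-rich iodide with two ortho substituents, so oxidative addition and acyl transfer are hindered. More seriously, A4 carries five identical acetals; unmasking the ring A oxygens unmasks O2' of ring B as well, so ring C must be closed with free phenols on both sides of the diketone and two chromones can form. The chosen strategy offers instead ring A hydroxyls that are created free while ring B stays masked (compound 16), which makes the closure unambiguous, and it needs two protecting groups instead of five.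

Alternative 3: The C4–C4a and O1–C2 bonds are cut. In the forward key step phloroglucinol A8 and the α-prenyl aroylacetate A9 are heated neat at about 240 °C (Mentzer pyrone synthesis) to give chromone A7 in one operation. In its favour it is the shortest route, ring A needs no protection, and the acidic hydrogen between the two carbonyls of A9, which defeats a polyanion acylation, makes its prenylation easy. On brevity it is clearly stronger than the chosen route. Against it, no acid- or heat-labile phenol protection on ring B survives a phenol melt at that temperature, so ring B must carry methyl ethers. A7 then has three methoxy groups, and the target requires removal of those on O2' and O5' while the one on O4' and the prenyl alkene stay untouched, for which there is no handle. The prenyl group and the keto ester are also at risk at 240 °C. The chosen strategy is longer, but every oxygen ends in its correct state under mild conditions.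

Key step: step 7

## Route

Step 1
Reactants: 1 methoxyhydroquinone
Product: 2 2-methoxy-1,4-bis(methoxymethoxy)benzene
Conditions: MOMCl (2.6 equiv), i-Pr2NEt (3 equiv), CH2Cl2, 0 °C to rt, argon
Reagents that add atoms: chloromethyl methyl ether, COCCl
Why: Williamson-type O-alkylation of both phenols by the reactive α-chloro ether under amine base; air is excluded because the deprotonated hydroquinone is easily oxidised.

Step 2
Reactants: 2 2-methoxy-1,4-bis(methoxymethoxy)benzene
Product: 3 1-bromo-4-methoxy-2,5-bis(methoxymethoxy)benzene
Conditions: NBS (1.05 equiv), MeCN, 0 °C to rt, dark
Reagents that add atoms: N-bromosuccinimide, O=C1CCC(=O)N1Br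
Why: Electrophilic aromatic bromination; C5 of 2 is para to the methoxy group and ortho to an acetal oxygen, whereas C6 has one ortho oxygen only and C3 is flanked by two substituents, so bromine should enter para to the methoxy group as in other 1,2,4-trialkoxybenzenes; succinimide is too weak an acid to cleave the acetals.

Step 3
Reactants: 3 1-bromo-4-methoxy-2,5-bis(methoxymethoxy)benzene
Product: 5 methyl 4-methoxy-2,5-bis(methoxymethoxy)benzoate, via aryllithium 4 (not isolated)
Conditions: n-BuLi (1.05 equiv), THF, −78 °C; cannulate into ClCO2Me (3 equiv), THF, −78 °C to rt
Reagents that add atoms: methyl chloroformate, COC(=O)Cl; n-butyllithium, [Li]CCCC (lithium of intermediate 4 only)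
Why: Bromine–lithium exchange is faster than deprotonation and fixes the carbanion at the brominated carbon, whereas direct lithiation of 2 would be expected between the two oxygens at C3; inverse addition into excess chloroformate gives the ester and keeps 4 from adding to the product.

Step 4
Reactants: 6 N-methoxy-N-methylacetamide, 7 prenyl bromide
Product: 9 N-methoxy-N,5-dimethylhex-4-enamide, via lithium enolate 8 (not isolated)
Conditions: LiN(i-Pr)2 (1.05 equiv), THF, −78 °C; 7 (1.1 equiv), DMPU, −78 to −20 °C
Reagents that add atoms: lithium diisopropylamide, CC(C)N([Li])C(C)C (lithium of intermediate 8 only)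
Why: Alkylation of an amide enolate at the primary carbon of the allylic bromide (SN2), which gives the linear prenyl chain; the Weinreb amide does not self-condense at low temperature and is the acyl donor of step 5.

Step 5
Reactants: 10 triacetic acid lactone, 9 N-methoxy-N,5-dimethylhex-4-enamide
Product: 12 4-hydroxy-6-(6-methyl-2-oxohept-5-en-1-yl)-2H-pyran-2-one, via dilithio pyranone 11 (not isolated)
Conditions: LiN(i-Pr)2 (2.3 equiv), THF–DMPU, −78 to −40 °C; 9 (1.0 equiv), −78 to 0 °C; cold 1 M HCl to pH 3
Reagents that add atoms: lithium diisopropylamide, CC(C)N([Li])C(C)C (lithium of intermediate 11 only)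
Why: Polyanion acylation: after the hydroxyl, the vinylogous methyl group of 10 is deprotonated, and this last-formed carbanion, not the oxyanion or ring carbon C3, is the most nucleophilic site; the Weinreb amide releases the ketone only on work-up, so there is no over-addition and the acidic product consumes no base.

Step 6
Reactants: 12 4-hydroxy-6-(6-methyl-2-oxohept-5-en-1-yl)-2H-pyran-2-one, 5 methyl 4-methoxy-2,5-bis(methoxymethoxy)benzoate
Product: 14 4-hydroxy-6-{3-[4-methoxy-2,5-bis(methoxymethoxy)benzoyl]-6-methyl-2-oxohept-5-en-1-yl}-2H-pyran-2-one (racemic), via trilithio pyranone 13 (not isolated)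
Conditions: 12 (2.2 equiv), LiN(i-Pr)2 (6.8 equiv), THF–DMPU, −78 to 0 °C; 5 (1.0 equiv), 0 °C to rt; cold 1 M HCl to pH 3
Reagents that add atoms: lithium diisopropylamide, CC(C)N([Li])C(C)C (lithium of intermediate 13 only)
Why: Claisen-type terminal acylation of a polyanion by an aromatic ester: the third carbanion, at the ketone α' carbon that already bears the prenyl chain, is the most basic and reacts first, and ester 5 has no α-hydrogen to quench it; the more acidic diketone product takes up a second equivalent of 13, hence the excess of 12, which should be recoverable.

Step 7
Reactants: 14 4-hydroxy-6-{3-[4-methoxy-2,5-bis(methoxymethoxy)benzoyl]-6-methyl-2-oxohept-5-en-1-yl}-2H-pyran-2-one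
Product: 16 1-[4-methoxy-2,5-bis(methoxymethoxy)phenyl]-2-(3-methylbut-2-en-1-yl)-3-(2,4,6-trihydroxyphenyl)propane-1,3-dione (racemic), via tetraketo ester 15 (not isolated)
Conditions: Mg(OMe)2 (8 equiv), MeOH, 50 °C to reflux, argon; then cold 1 M HCl to pH 3
Reagents that add atoms: magnesium methoxide, CO[Mg]OC (methoxy group of intermediate 15 only; none of its atoms remains in 16)
Why: Magnesium methoxide should first add to the lactone carbonyl of the pyranone and open it, as it does with 10 itself, giving the magnesium chelate of tetraketo ester 15 in which C1 is again a methyl ester. Within this chelate the enolate carbon C6 attacks C1 and expels methoxide (Claisen or Dieckmann-type acyl substitution), the closest known reaction being the Mg(OMe)2-mediated cyclisation of 3,5,7-triketo esters to acylphloroglucinols. Ring A closes in a 6-exo-trig mode with the enolate double bond outside the new ring, and the triketo tautomer first formed aromatises at once to the triol, which makes the step irreversible. No stereocentre is created, and C8 remains an enolisable racemic centre. The selectivity needed is Claisen closure (C6 onto C1) over the aldol closures (C2 onto C7, C4 onto C9) and over retro-Claisen loss of the aroyl group. The substrate helps because its most acidic hydrogen is on C8, so C7 and C9 are held as a magnesium diketonate that is a poor aldol acceptor and is screened by the prenyl branch, while the anhydrous alkoxide medium keeps C1 as an ester, the acceptor the Claisen mode requires. Return of the C5 oxygen onto C1 only regenerates 14 and is reversible, so it should not drain material.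

Step 8
Reactants: 16 1-[4-methoxy-2,5-bis(methoxymethoxy)phenyl]-2-(3-methylbut-2-en-1-yl)-3-(2,4,6-trihydroxyphenyl)propane-1,3-dione
Product: 18 5,7-dihydroxy-2-[4-methoxy-2,5-bis(methoxymethoxy)phenyl]-3-(3-methylbut-2-en-1-yl)-4H-chromen-4-one, via hemiketal 17 (not isolated)
Conditions: NaOAc (3 equiv), AcOH, 70 °C
Reagents that add atoms: none
Why: Cyclodehydration of an ortho-hydroxyaryl 1,3-diketone, the closing stage of a Baker–Venkataraman flavone synthesis: a ring A hydroxyl adds to the C2 carbonyl and hemiketal 17 loses water to give the pyranone; the two ortho hydroxyls of ring A are equivalent and the ortho oxygen of ring B is still an acetal, so only one chromone can form, and the acetate buffer should be too weakly acidic to cleave aryl methoxymethyl ethers at this temperature.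

Step 9
Reactants: 18 5,7-dihydroxy-2-[4-methoxy-2,5-bis(methoxymethoxy)phenyl]-3-(3-methylbut-2-en-1-yl)-4H-chromen-4-one
Product: 19 2-(2,5-dihydroxy-4-methoxyphenyl)-5,7-dihydroxy-3-(3-methylbut-2-en-1-yl)-4H-chromen-4-one
Conditions: 3 M aq. HCl–MeOH (1:4), 50 °C, argon
Reagents that add atoms: none
Why: Acid-catalysed acetal exchange with methanol removes both methoxymethyl groups as dimethoxymethane; the chromone and the C-prenyl group tolerate dilute methanolic acid at moderate temperature, and the hydroquinone is set free only here, under acidic, non-oxidising conditions.

## Compound list

1 | methoxyhydroquinone (2-methoxybenzene-1,4-diol) | COc1cc(O)ccc1O | starting material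
2 | 2-methoxy-1,4-bis(methoxymethoxy)benzene | COc1cc(OCOC)ccc1OCOC | intermediate
3 | 1-bromo-4-methoxy-2,5-bis(methoxymethoxy)benzene | COCOc1cc(OC)c(OCOC)cc1Br | intermediate
4 | [4-methoxy-2,5-bis(methoxymethoxy)phenyl]lithium | [Li]c1cc(OCOC)c(OC)cc1OCOC | intermediate (not isolated)
5 | methyl 4-methoxy-2,5-bis(methoxymethoxy)benzoate | COC(=O)c1cc(OCOC)c(OC)cc1OCOC | intermediate
6 | N-methoxy-N-methylacetamide | CON(C)C(C)=O | starting material
7 | prenyl bromide (1-bromo-3-methylbut-2-ene) | CC(C)=CCBr | starting material
8 | lithium enolate of 6 (lithium 1-[methoxy(methyl)amino]ethen-1-olate) | C=C(O[Li])N(C)OC | intermediate (not isolated)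
9 | N-methoxy-N,5-dimethylhex-4-enamide | CON(C)C(=O)CCC=C(C)C | intermediate
10 | triacetic acid lactone (4-hydroxy-6-methyl-2H-pyran-2-one) | Cc1cc(O)cc(=O)o1 | starting material
11 | dilithio derivative of 10 (lithium 6-(lithiomethyl)-2-oxo-2H-pyran-4-olate) | [Li]CC1=CC(O[Li])=CC(=O)O1 | intermediate (not isolated)
12 | 4-hydroxy-6-(6-methyl-2-oxohept-5-en-1-yl)-2H-pyran-2-one | CC(C)=CCCC(=O)Cc1cc(O)cc(=O)o1 | intermediate
13 | trilithio derivative of 12 (oxyanion, side-chain enolate and α' carbanion) | CC(C)=CCC([Li])C(O[Li])=Cc1cc(O[Li])cc(=O)o1 | intermediate (not isolated)
14 | 4-hydroxy-6-{3-[4-methoxy-2,5-bis(methoxymethoxy)benzoyl]-6-methyl-2-oxohept-5-en-1-yl}-2H-pyran-2-one (racemic) | CC(C)=CCC(C(=O)Cc1cc(O)cc(=O)o1)C(=O)c1cc(OCOC)c(OC)cc1OCOC | intermediate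
15 | methyl 9-[4-methoxy-2,5-bis(methoxymethoxy)phenyl]-8-(3-methylbut-2-en-1-yl)-3,5,7,9-tetraoxononanoate (racemic) | COC(=O)CC(=O)CC(=O)CC(=O)C(CC=C(C)C)C(=O)c1cc(OCOC)c(OC)cc1OCOC | intermediate (not isolated)
16 | 1-[4-methoxy-2,5-bis(methoxymethoxy)phenyl]-2-(3-methylbut-2-en-1-yl)-3-(2,4,6-trihydroxyphenyl)propane-1,3-dione (racemic) | CC(C)=CCC(C(=O)c1c(O)cc(O)cc1O)C(=O)c1cc(OCOC)c(OC)cc1OCOC | intermediate
17 | 2,5,7-trihydroxy-2-[4-methoxy-2,5-bis(methoxymethoxy)phenyl]-3-(3-methylbut-2-en-1-yl)-2,3-dihydro-4H-chromen-4-one (racemic mixture of diastereomers) | CC(C)=CCC1C(=O)c2c(O)cc(O)cc2OC1(O)c1cc(OCOC)c(OC)cc1OCOC | intermediate (not isolated)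
18 | 5,7-dihydroxy-2-[4-methoxy-2,5-bis(methoxymethoxy)phenyl]-3-(3-methylbut-2-en-1-yl)-4H-chromen-4-one | COCOc1cc(OC)c(OCOC)cc1-c1oc2cc(O)cc(O)c2c(=O)c1CC=C(C)C | intermediate
19 | 2-(2,5-dihydroxy-4-methoxyphenyl)-5,7-dihydroxy-3-(3-methylbut-2-en-1-yl)-4H-chromen-4-one | COc1cc(O)c(-c2oc3cc(O)cc(O)c3c(=O)c2CC=C(C)C)cc1O | target

## Step count and least certain steps

Total step count: 9. Longest linear sequence: 7 steps (1 to 2 to 3 to 5 to 14 to 16 to 18 to 19, steps 1, 2, 3, 6, 7, 8, 9).

Step 7 (key step). Opening of the hydroxypyranone needs heat, and at that temperature the released chain may close by aldol condensation (C2 onto C7) or lose its aroyl group by retro-Claisen methanolysis before the Claisen mode takes place; ring opening may also fail to compete with return to the lactone. The fallback separates chain release from ring closure. It sets out from 10 and rejoins the route at 15. Lactone 10 is opened with Mg(OMe)2 in hot methanol to methyl 3,5-dioxohexanoate F1. The trianion of F1 (three equivalents of LiN(i-Pr)2) is acylated at its terminal carbon by amide 9 to give methyl 11-methyl-3,5,7-trioxododec-10-enoate F2, which is used crude. The tetra-anion of F2 is aroylated at C8 by ester 5 to give 15, isolated after a cold acidic quench. Chain 15 is then cyclised with Mg(OMe)2 at room temperature to 16, without the hot ring-opening stage.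

Step 6. A branched secondary carbanion must attack an electron-rich, ortho-substituted ester, so proton transfer, low conversion or acylation at the pyranone oxyanion may take over. The fallback replaces acylation by aldol addition and oxidation. It sets out from 3 and 12 and rejoins at 14. Aryllithium 4, made from 3 as in step 3, is formylated with N,N-dimethylformamide to 4-methoxy-2,5-bis(methoxymethoxy)benzaldehyde F3. Trianion 13 adds to this far more electrophilic aldehyde at −78 °C to give 4-hydroxy-6-{3-[hydroxy(4-methoxy-2,5-bis(methoxymethoxy)phenyl)methyl]-6-methyl-2-oxohept-5-en-1-yl}-2H-pyran-2-one F4 as a diastereomer mixture. Oxidation of the benzylic alcohol with MnO2 in CH2Cl2 (or Dess–Martin periodinane) then gives 14.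

Step 5. The dilithio salt 11 may form incompletely or stay insoluble, so that the mono-anion reacts at oxygen or at ring carbon C3, or not at all. The fallback masks the hydroxyl so that a soluble mono-anion suffices. It sets out from 10 and rejoins at 12. Lactone 10 is converted with MOMCl and i-Pr2NEt into 4-(methoxymethoxy)-6-methyl-2H-pyran-2-one F5. Lateral lithiation of its methyl group with one equivalent of LiN(i-Pr)2 and acylation with 9 gives 4-(methoxymethoxy)-6-(6-methyl-2-oxohept-5-en-1-yl)-2H-pyran-2-one F6. Brief treatment with dilute methanolic HCl removes the very labile vinylogous acetal and gives 12; no ring B acetal is present at this stage.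

Step 8. Dehydration of hemiketal 17 may be sluggish under a buffer mild enough to preserve the acetals, or the ring B acetal may be partly lost before closure is complete, which would let the ring B hydroxyl compete for C4. The fallback gives up the stepwise order. It sets out from 16 and rejoins at 19. Compound 16 is treated directly with dilute methanolic HCl so that closure and deprotection run in one operation. This relies on hemiketal 17 having already formed from a ring A hydroxyl while ring B was masked, and on its acid-catalysed dehydration through a stabilised oxocarbenium ion being faster than acetal cleavage.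

## Further compounds

F1 | step 7 | methyl 3,5-dioxohexanoate | COC(=O)CC(=O)CC(C)=O
F2 | step 7 | methyl 11-methyl-3,5,7-trioxododec-10-enoate | COC(=O)CC(=O)CC(=O)CC(=O)CCC=C(C)C
F3 | step 6 | 4-methoxy-2,5-bis(methoxymethoxy)benzaldehyde | COCOc1cc(OC)c(OCOC)cc1C=O
F4 | step 6 | 4-hydroxy-6-{3-[hydroxy(4-methoxy-2,5-bis(methoxymethoxy)phenyl)methyl]-6-methyl-2-oxohept-5-en-1-yl}-2H-pyran-2-one (racemic mixture of diastereomers) | CC(C)=CCC(C(O)c1cc(OCOC)c(OC)cc1OCOC)C(=O)Cc1cc(O)cc(=O)o1
F5 | step 5 | 4-(methoxymethoxy)-6-methyl-2H-pyran-2-one | COCOc1cc(C)oc(=O)c1
F6 | step 5 | 4-(methoxymethoxy)-6-(6-methyl-2-oxohept-5-en-1-yl)-2H-pyran-2-one | COCOc1cc(CC(=O)CCC=C(C)C)oc(=O)c1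
F0 | step 8 | none | none
A1 | alternative 1 | 2-(2-hydroxy-4,5-dimethoxyphenyl)-5,7-bis(methoxymethoxy)-3-(3-methylbut-2-en-1-yl)-4H-chromen-4-one | COCOc1cc(OCOC)c2c(c1)oc(-c1cc(OC)c(OC)cc1O)c(CC=C(C)C)c2=O
A2 | alternative 1 | 2-ethynyl-5,7-bis(methoxymethoxy)-3-(3-methylbut-2-en-1-yl)-4H-chromen-4-one | C#Cc1oc2cc(OCOC)cc(OCOC)c2c(=O)c1CC=C(C)C
A3 | alternative 1 | pentacarbonyl[methoxy(1-methoxyethenyl)methylidene]chromium, Cr(CO)5[C(OMe)C(OMe)=CH2] | COC(=C)C(OC)=[Cr].[C-]#[O+].[C-]#[O+].[C-]#[O+].[C-]#[O+].[C-]#[O+]
A4 | alternative 2 | 1-[4-methoxy-2,5-bis(methoxymethoxy)phenyl]-2-(3-methylbut-2-en-1-yl)-3-[2,4,6-tris(methoxymethoxy)phenyl]propane-1,3-dione (racemic) | COCOc1cc(OCOC)c(C(=O)C(CC=C(C)C)C(=O)c2cc(OCOC)c(OC)cc2OCOC)c(OCOC)c1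
A5 | alternative 2 | 2-iodo-1,3,5-tris(methoxymethoxy)benzene | COCOc1cc(OCOC)c(I)c(OCOC)c1
A6 | alternative 2 | 1-[4-methoxy-2,5-bis(methoxymethoxy)phenyl]-5-methylhex-4-en-1-one | CC(C)=CCCC(=O)c1cc(OCOC)c(OC)cc1OCOC
A7 | alternative 3 | 5,7-dihydroxy-3-(3-methylbut-2-en-1-yl)-2-(2,4,5-trimethoxyphenyl)-4H-chromen-4-one | COc1cc(OC)c(-c2oc3cc(O)cc(O)c3c(=O)c2CC=C(C)C)cc1OC
A8 | alternative 3 | phloroglucinol (benzene-1,3,5-triol) | Oc1cc(O)cc(O)c1
A9 | alternative 3 | ethyl 5-methyl-2-(2,4,5-trimethoxybenzoyl)hex-4-enoate (racemic) | CCOC(=O)C(CC=C(C)C)C(=O)c1cc(OC)c(OC)cc1OC
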